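**Retrosynthetic overview**
- The target comes from a macrocyclic C8 alcohol by Mitsunobu esterification with (2S,3S)-epoxyangelic acid, with inversion at C8; no ring is formed after the macrocyclisation.
- The ten-membered carbocycle is closed last, at C7–C8, by an intramolecular Nozaki–Hiyama allylation of an open-chain aldehyde that carries a 3-(bromomethyl)butenolide. The enabling feature is the homoallylic alcohol unit C13=C11–C7–C8–O8: the exocyclic methylene sits on the γ-lactone ring (O–C12–C11–C7–C6), and C7–C8 is a bond of the carbocycle but not of the lactone.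
- The cyclisation precursor is built from the butenolide (ring-closing metathesis of a 2-(bromomethyl)acrylate), the C1–C10 oxirane (Shi epoxidation), C3 (CBS reduction) and the C3–C4 bond (Nozaki–Hiyama–Kishi coupling of a Z-vinyl iodide with a β,γ-unsaturated aldehyde).
- The fragments come from (S)-but-3-ene-1,2-diol (C5–C7, Stork–Zhao olefination for the 4Z alkene), but-3-yn-1-ol (C8–C10/C1–C3, Negishi carboalumination and ethylene oxide) and methyl angelate (epoxy acid, Sharpless epoxidation).
- Order of ring formation: side-chain oxirane (made separately), C1–C10 oxirane, γ-lactone, ten-membered carbocycle.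

Key step: step 21

Remark: germacranolide numbering is used (C1/C10 oxirane, C3 isovalerate carbinol, C4=C5 Z-alkene, C6 lactone CH–O, C7 ring fusion, C8 epoxy-ester carbinol, C11=C13 methylene, C12 carbonyl). The closed transition state of step 21 is expected to give the 8S carbinol, and the route is written for that outcome.

**Route**

Step 1
Reactants: 1 (S)-but-3-ene-1,2-diol
Product: 2 (S)-3,4-bis(tert-butyldimethylsilyloxy)but-1-ene
Conditions: TBSCl (2.3 equiv), imidazole, DMF, rt
Reagents that add atoms: tert-butyldimethylsilyl chloride, CC(C)(C)[Si](C)(C)Cl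
Why: Imidazole-promoted silylation of both hydroxyls; the stereocentre (C6 of the target) comes from the chiral pool and is not touched.

Step 2
Reactants: 2 (S)-3,4-bis(tert-butyldimethylsilyloxy)but-1-ene
Product: 3 (S)-2-(tert-butyldimethylsilyloxy)but-3-en-1-ol
Conditions: HF·pyridine, pyridine, THF, 0 °C
Reagents that add atoms: none
Why: Selective desilylation, because the primary silyl ether is cleaved much faster than the hindered secondary allylic one.

Step 3
Reactants: 3 (S)-2-(tert-butyldimethylsilyloxy)but-3-en-1-ol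
Product: 4 (S)-2-(tert-butyldimethylsilyloxy)but-3-enal
Conditions: Dess–Martin periodinane, NaHCO3, CH2Cl2, 0 °C; used crude at once
Reagents that add atoms: none
Why: Buffered Dess–Martin oxidation gives the α-silyloxy aldehyde under non-basic conditions, which should avoid epimerisation and migration of the double bond.

Step 4
Reactants: 4 (S)-2-(tert-butyldimethylsilyloxy)but-3-enal
Product: 5 (3S,4Z)-3-(tert-butyldimethylsilyloxy)-5-iodohexa-1,4-diene
Conditions: EtPPh3I, n-BuLi, THF; I2, −78 °C; NaHMDS, −20 °C; then 4, −78 °C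
Reagents that add atoms: ethyltriphenylphosphonium iodide, CC[P+](c1ccccc1)(c1ccccc1)c1ccccc1.[I-]; iodine, II
Why: Stork–Zhao olefination with the α-iodo ylide should give the (Z)-2-iodoalkene under kinetic control, which fixes the C4=C5 geometry (iodine cis to C6).

Step 5
Reactants: 6 but-3-yn-1-ol
Product: 7 4-methoxybenzyl but-3-ynyl ether
Conditions: NaH, PMBCl, Bu4NI (cat.), THF–DMF, 0 °C → rt
Reagents that add atoms: 4-methoxybenzyl chloride, COc1ccc(CCl)cc1
Why: Williamson etherification protects the future C8 oxygen as a PMB ether that can be removed oxidatively under neutral conditions late in the route.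

Step 6
Reactants: 7 4-methoxybenzyl but-3-ynyl ether
Product: 9 (E)-6-(4-methoxybenzyloxy)-4-methylhex-3-en-1-ol, via alkenylalane 8 (not isolated)
Conditions: AlMe3, Cp2ZrCl2 (cat.), CH2Cl2, 0 °C → rt; then n-BuLi, hexane–THF, −40 °C; ethylene oxide, −40 °C → rt; aq. Rochelle salt
Reagents that add atoms: trimethylaluminium, C[Al](C)C; ethylene oxide, C1CO1
Why: Negishi syn-carboalumination puts methyl on the internal and aluminium on the terminal alkyne carbon, and the derived alanate opens ethylene oxide with retention, which gives the E-trisubstituted C1=C10 alkene.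

Step 7
Reactants: 9 (E)-6-(4-methoxybenzyloxy)-4-methylhex-3-en-1-ol
Product: 10 (E)-6-(4-methoxybenzyloxy)-4-methylhex-3-enal
Conditions: Dess–Martin periodinane, NaHCO3, CH2Cl2, 0 °C; used at once
Reagents that add atoms: none
Why: Buffered Dess–Martin oxidation should give the β,γ-unsaturated aldehyde without migration of the double bond into conjugation.

Step 8
Reactants: 11 methyl angelate (methyl (Z)-2-methylbut-2-enoate)
Product: 12 (Z)-2-methylbut-2-en-1-ol
Conditions: DIBAL-H (2.2 equiv), Et2O, −78 → 0 °C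
Reagents that add atoms: none
Why: DIBAL-H 1,2-reduction of the ester gives the allylic alcohol with retention of the Z geometry.

Step 9
Reactants: 12 (Z)-2-methylbut-2-en-1-ol
Product: 13 [(2R,3S)-2,3-dimethyloxiran-2-yl]methanol
Conditions: Ti(OiPr)4 (10 mol%), D-(−)-diethyl tartrate (12 mol%), t-BuOOH, 4 Å MS, CH2Cl2, −20 °C
Reagents that add atoms: tert-butyl hydroperoxide, CC(C)(C)OO
Why: Sharpless asymmetric epoxidation, in which D-(−)-tartrate directs oxygen to the face that gives the (2R,3S)-epoxy alcohol, so both side-chain stereocentres are set by the reagent.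

Step 10
Reactants: 13 [(2R,3S)-2,3-dimethyloxiran-2-yl]methanol
Product: 14 (2S,3S)-2,3-dimethyloxirane-2-carboxylic acid
Conditions: TEMPO (cat.), PhI(OAc)2, MeCN–H2O, rt
Reagents that add atoms: water, O
Why: TEMPO/PhI(OAc)2 oxidation takes the primary alcohol to the acid without touching the oxirane; the C2 descriptor changes from R to S without change of configuration.

Step 11
Reactants: 5 (3S,4Z)-3-(tert-butyldimethylsilyloxy)-5-iodohexa-1,4-diene; 10 (E)-6-(4-methoxybenzyloxy)-4-methylhex-3-enal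
Product: 15 (3S,4Z,8E)-3-(tert-butyldimethylsilyloxy)-11-(4-methoxybenzyloxy)-5,9-dimethylundeca-1,4,8-trien-6-ol (both C6 epimers)
Conditions: CrCl2 (5 equiv), NiCl2 (2 mol%), DMSO, rt
Reagents that add atoms: none
Why: Nozaki–Hiyama–Kishi coupling forms C3–C4 by chemoselective, non-basic 1,2-addition of the vinylchromium reagent with retention of the Z geometry; the new carbinol (C3 of the target) is not controlled here and is corrected in steps 12–13.

Step 12
Reactants: 15 (3S,4Z,8E)-3-(tert-butyldimethylsilyloxy)-11-(4-methoxybenzyloxy)-5,9-dimethylundeca-1,4,8-trien-6-ol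
Product: 16 (3S,4Z,8E)-3-(tert-butyldimethylsilyloxy)-11-(4-methoxybenzyloxy)-5,9-dimethylundeca-1,4,8-trien-6-one
Conditions: Dess–Martin periodinane, NaHCO3, CH2Cl2, 0 °C
Reagents that add atoms: none
Why: Dess–Martin oxidation merges both carbinol epimers into one enone under buffered conditions that should leave the β′,γ′-alkene in place.

Step 13
Reactants: 16 (3S,4Z,8E)-3-(tert-butyldimethylsilyloxy)-11-(4-methoxybenzyloxy)-5,9-dimethylundeca-1,4,8-trien-6-one
Product: 17 (3S,4Z,6S,8E)-3-(tert-butyldimethylsilyloxy)-11-(4-methoxybenzyloxy)-5,9-dimethylundeca-1,4,8-trien-6-ol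
Conditions: (R)-2-methyl-CBS-oxazaborolidine, catecholborane, toluene, −78 °C
Reagents that add atoms: none
Why: Corey–Bakshi–Shibata reduction, in which the α-branched alkenyl group acts as the large substituent, so the (R)-catalyst should give the 6S alcohol (C3 of the target) under reagent control.

Step 14
Reactants: 17 (3S,4Z,6S,8E)-3-(tert-butyldimethylsilyloxy)-11-(4-methoxybenzyloxy)-5,9-dimethylundeca-1,4,8-trien-6-ol
Product: 18 (3S,4Z,6S,8E)-3-(tert-butyldimethylsilyloxy)-11-(4-methoxybenzyloxy)-5,9-dimethylundeca-1,4,8-trien-6-yl 3-methylbutanoate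
Conditions: isovaleryl chloride, pyridine, DMAP (cat.), CH2Cl2, 0 °C
Reagents that add atoms: 3-methylbutanoyl chloride, CC(C)CC(=O)Cl
Why: Acylation of the secondary allylic alcohol installs the isovalerate of the target with retention.

Step 15
Reactants: 18 (3S,4Z,6S,8E)-3-(tert-butyldimethylsilyloxy)-11-(4-methoxybenzyloxy)-5,9-dimethylundeca-1,4,8-trien-6-yl 3-methylbutanoate
Product: 19 (3S,4Z,6S)-3-(tert-butyldimethylsilyloxy)-7-{(2R,3R)-3-[2-(4-methoxybenzyloxy)ethyl]-3-methyloxiran-2-yl}-5-methylhepta-1,4-dien-6-yl 3-methylbutanoate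
Conditions: D-fructose-derived Shi ketone (0.3 equiv), Oxone, K2CO3, Bu4NHSO4, MeCN–dimethoxymethane–aq. borate buffer, 0 °C
Reagents that add atoms: Oxone (potassium peroxymonosulfate), [K+].[O-]S(=O)(=O)OO
Why: Shi epoxidation, in which the fructose-derived dioxirane should epoxidise the electron-rich E-trisubstituted alkene through a spiro transition state to the (R,R)-oxirane under reagent control, while the vinyl group and the hindered, doubly oxygen-flanked Z-alkene react far more slowly.

Step 16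
Reactants: 19 (3S,4Z,6S)-3-(tert-butyldimethylsilyloxy)-7-{(2R,3R)-3-[2-(4-methoxybenzyloxy)ethyl]-3-methyloxiran-2-yl}-5-methylhepta-1,4-dien-6-yl 3-methylbutanoate
Product: 20 (3S,4Z,6S)-3-hydroxy-7-{(2R,3R)-3-[2-(4-methoxybenzyloxy)ethyl]-3-methyloxiran-2-yl}-5-methylhepta-1,4-dien-6-yl 3-methylbutanoate
Conditions: TBAF–AcOH (1:1), THF, 0 °C → rt
Reagents that add atoms: none
Why: Fluoride-mediated desilylation buffered with acetic acid should free the C6 hydroxyl without acyl migration across the Z-alkene or opening of the oxirane.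

Step 17
Reactants: 20 (3S,4Z,6S)-3-hydroxy-7-{(2R,3R)-3-[2-(4-methoxybenzyloxy)ethyl]-3-methyloxiran-2-yl}-5-methylhepta-1,4-dien-6-yl 3-methylbutanoate
Product: 21 (3S,4Z,6S)-7-{(2R,3R)-3-[2-(4-methoxybenzyloxy)ethyl]-3-methyloxiran-2-yl}-5-methyl-6-(3-methylbutanoyloxy)hepta-1,4-dien-3-yl 2-(bromomethyl)prop-2-enoate
Conditions: 2-(bromomethyl)acrylic acid, DIC, DMAP (5 mol%), CH2Cl2, −20 → 0 °C
Reagents that add atoms: 2-(bromomethyl)acrylic acid, OC(=O)C(=C)CBr
Why: Carbodiimide (Steglich-type) esterification with retention at C6 brings in C11, C12 and C13 together with the allylic bromide.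

Step 18
Reactants: 21 (3S,4Z,6S)-7-{(2R,3R)-3-[2-(4-methoxybenzyloxy)ethyl]-3-methyloxiran-2-yl}-5-methyl-6-(3-methylbutanoyloxy)hepta-1,4-dien-3-yl 2-(bromomethyl)prop-2-enoate
Product: 22 (5R)-3-(bromomethyl)-5-[(1Z,3S)-2-methyl-3-(3-methylbutanoyloxy)-4-{(2R,3R)-3-[2-(4-methoxybenzyloxy)ethyl]-3-methyloxiran-2-yl}but-1-en-1-yl]furan-2(5H)-one
Conditions: Hoveyda–Grubbs II (10 mol%), toluene (5 mM), 80 °C
Reagents that add atoms: none
Why: Ring-closing metathesis between the vinyl group and the 1,1-disubstituted acrylate closes the γ-lactone as a butenolide with loss of ethylene; no stereocentre is touched (the C6 descriptor changes to R only through the priority rules).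

Step 19
Reactants: 22 (5R)-3-(bromomethyl)-5-[(1Z,3S)-2-methyl-3-(3-methylbutanoyloxy)-4-{(2R,3R)-3-[2-(4-methoxybenzyloxy)ethyl]-3-methyloxiran-2-yl}but-1-en-1-yl]furan-2(5H)-one
Product: 23 (5R)-3-(bromomethyl)-5-[(1Z,3S)-4-{(2R,3R)-3-(2-hydroxyethyl)-3-methyloxiran-2-yl}-2-methyl-3-(3-methylbutanoyloxy)but-1-en-1-yl]furan-2(5H)-one
Conditions: DDQ, CH2Cl2–pH 7 buffer, 0 °C
Reagents that add atoms: none
Why: Oxidative PMB cleavage with DDQ under buffered neutral conditions frees the C8 alcohol in the presence of the allylic bromide, butenolide and oxirane.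

Step 20
Reactants: 23 (5R)-3-(bromomethyl)-5-[(1Z,3S)-4-{(2R,3R)-3-(2-hydroxyethyl)-3-methyloxiran-2-yl}-2-methyl-3-(3-methylbutanoyloxy)but-1-en-1-yl]furan-2(5H)-one
Product: 24 (5R)-3-(bromomethyl)-5-[(1Z,3S)-2-methyl-3-(3-methylbutanoyloxy)-4-{(2R,3R)-3-methyl-3-(2-oxoethyl)oxiran-2-yl}but-1-en-1-yl]furan-2(5H)-one
Conditions: Dess–Martin periodinane, NaHCO3, CH2Cl2, 0 °C; filtered and used at once
Reagents that add atoms: none
Why: Buffered Dess–Martin oxidation gives the base-sensitive β,γ-epoxy aldehyde under non-basic conditions.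

Step 21
Reactants: 24 (5R)-3-(bromomethyl)-5-[(1Z,3S)-2-methyl-3-(3-methylbutanoyloxy)-4-{(2R,3R)-3-methyl-3-(2-oxoethyl)oxiran-2-yl}but-1-en-1-yl]furan-2(5H)-one
Product: 26 (1R,3S,4Z,6R,7R,8S,10R)-1,10-epoxy-8-hydroxy-3-(3-methylbutanoyloxy)germacra-4,11(13)-dien-12,6-olide, via allylchromium species 25 (not isolated)
Conditions: CrCl2 (10 equiv), THF, rt, slow addition of 24 (final 2 mM); pH 7 buffer work-up
Reagents that add atoms: none
Why: Cr(II) reduces the allylic C–Br bond to the allylchromium(III) species 25 (Cr on C13), which adds through its γ-carbon C7 to the tethered C8 aldehyde in a six-membered Zimmerman–Traxler transition state (SE2′), so that one event forms C7–C8, moves the butenolide double bond to the exocyclic C11=C13 position and creates the C8 carbinol. The closest known reaction type is the Nozaki–Hiyama (Barbier-type) allylation of aldehydes with 3-(bromomethyl)furan-2(5H)-ones to β-(hydroxyalkyl)-α-methylene-γ-butyrolactones, together with Cr(II)-mediated allylation macrocyclisations of 2-(bromomethyl)acrylates that close germacrane rings. The ten-membered carbocycle closes in a 10-exo-trig addition to the aldehyde, with the lactone and both oxiranes already in place. C7 is controlled by C6: closure anti to the C6–C5 bond gives a C5–C6–C7–C8 torsion near 150° (trans-fused lactone), whereas syn closure would need a nearly eclipsed torsion in the forming medium ring. C8 is controlled by the chair transition state of the ring-locked E-type allyl unit with C9 pseudo-equatorial, since the pseudo-axial alternative pushes C9 against H6; this anti addition should give 8S, the epimer that step 22 inverts. The step needs chemoselectivity for the aldehyde over lactone, esters and oxirane (mild, non-basic organochromium; aldehyde made immediately before use), γ-regioselectivity (closed transition state) and intramolecularity (high dilution and slow addition).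

Step 22
Reactants: 26 (1R,3S,4Z,6R,7R,8S,10R)-1,10-epoxy-8-hydroxy-3-(3-methylbutanoyloxy)germacra-4,11(13)-dien-12,6-olide; 14 (2S,3S)-2,3-dimethyloxirane-2-carboxylic acid
Product: 27 (1R,3S,4Z,6R,7R,8R,10R)-8-[(2S,3S)-2,3-dimethyloxirane-2-carbonyloxy]-1,10-epoxy-3-(3-methylbutanoyloxy)germacra-4,11(13)-dien-12,6-olide (target, CNP0167461.1)
Conditions: PPh3, DIAD (betaine pre-formed), then 14 and 26, toluene, 0 °C → rt
Reagents that add atoms: none
Why: Mitsunobu esterification, in which the carboxylate of 14 displaces the C8 oxyphosphonium by SN2, which should invert C8 from S to R and install the epoxy ester; pre-forming the betaine keeps free phosphine away from the α-methylene lactone.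

**Compound list**
1 | (S)-but-3-ene-1,2-diol | C=C[C@H](O)CO | starting material
2 | (S)-3,4-bis(tert-butyldimethylsilyloxy)but-1-ene | C=C[C@H](O[Si](C)(C)C(C)(C)C)CO[Si](C)(C)C(C)(C)C | intermediate
3 | (S)-2-(tert-butyldimethylsilyloxy)but-3-en-1-ol | C=C[C@H](O[Si](C)(C)C(C)(C)C)CO | intermediate
4 | (S)-2-(tert-butyldimethylsilyloxy)but-3-enal | C=C[C@H](O[Si](C)(C)C(C)(C)C)C=O | intermediate
5 | (3S,4Z)-3-(tert-butyldimethylsilyloxy)-5-iodohexa-1,4-diene | C=C[C@H](O[Si](C)(C)C(C)(C)C)/C=C(/C)I | intermediate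
6 | but-3-yn-1-ol | C#CCCO | starting material
7 | 4-methoxybenzyl but-3-ynyl ether | C#CCCOCc1ccc(OC)cc1 | intermediate
8 | (E)-dimethyl[4-(4-methoxybenzyloxy)-2-methylbut-1-enyl]alane | C[Al](C)/C=C(\C)CCOCc1ccc(OC)cc1 | intermediate
9 | (E)-6-(4-methoxybenzyloxy)-4-methylhex-3-en-1-ol | OCC/C=C(\C)CCOCc1ccc(OC)cc1 | intermediate
10 | (E)-6-(4-methoxybenzyloxy)-4-methylhex-3-enal | O=CC/C=C(\C)CCOCc1ccc(OC)cc1 | intermediate
11 | methyl angelate | C/C=C(/C)C(=O)OC | starting material
12 | (Z)-2-methylbut-2-en-1-ol | C/C=C(/C)CO | intermediate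
13 | [(2R,3S)-2,3-dimethyloxiran-2-yl]methanol | OC[C@@]1(C)O[C@H]1C | intermediate
14 | (2S,3S)-2,3-dimethyloxirane-2-carboxylic acid | OC(=O)[C@@]1(C)O[C@H]1C | intermediate
15 | (3S,4Z,8E)-3-(tert-butyldimethylsilyloxy)-11-(4-methoxybenzyloxy)-5,9-dimethylundeca-1,4,8-trien-6-ol (C6 epimers) | C=C[C@H](O[Si](C)(C)C(C)(C)C)/C=C(/C)C(O)C/C=C(\C)CCOCc1ccc(OC)cc1 | intermediate
16 | (3S,4Z,8E)-3-(tert-butyldimethylsilyloxy)-11-(4-methoxybenzyloxy)-5,9-dimethylundeca-1,4,8-trien-6-one | C=C[C@H](O[Si](C)(C)C(C)(C)C)/C=C(/C)C(=O)C/C=C(\C)CCOCc1ccc(OC)cc1 | intermediate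
17 | (3S,4Z,6S,8E)-3-(tert-butyldimethylsilyloxy)-11-(4-methoxybenzyloxy)-5,9-dimethylundeca-1,4,8-trien-6-ol | C=C[C@H](O[Si](C)(C)C(C)(C)C)/C=C(/C)[C@@H](O)C/C=C(\C)CCOCc1ccc(OC)cc1 | intermediate
18 | (3S,4Z,6S,8E)-3-(tert-butyldimethylsilyloxy)-11-(4-methoxybenzyloxy)-5,9-dimethylundeca-1,4,8-trien-6-yl 3-methylbutanoate | C=C[C@H](O[Si](C)(C)C(C)(C)C)/C=C(/C)[C@@H](OC(=O)CC(C)C)C/C=C(\C)CCOCc1ccc(OC)cc1 | intermediate
19 | (3S,4Z,6S)-3-(tert-butyldimethylsilyloxy)-7-{(2R,3R)-3-[2-(4-methoxybenzyloxy)ethyl]-3-methyloxiran-2-yl}-5-methylhepta-1,4-dien-6-yl 3-methylbutanoate | C=C[C@H](O[Si](C)(C)C(C)(C)C)/C=C(/C)[C@@H](OC(=O)CC(C)C)C[C@H]1O[C@]1(C)CCOCc1ccc(OC)cc1 | intermediate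
20 | (3S,4Z,6S)-3-hydroxy-7-{(2R,3R)-3-[2-(4-methoxybenzyloxy)ethyl]-3-methyloxiran-2-yl}-5-methylhepta-1,4-dien-6-yl 3-methylbutanoate | C=C[C@H](O)/C=C(/C)[C@@H](OC(=O)CC(C)C)C[C@H]1O[C@]1(C)CCOCc1ccc(OC)cc1 | intermediate
21 | (3S,4Z,6S)-7-{(2R,3R)-3-[2-(4-methoxybenzyloxy)ethyl]-3-methyloxiran-2-yl}-5-methyl-6-(3-methylbutanoyloxy)hepta-1,4-dien-3-yl 2-(bromomethyl)prop-2-enoate | C=C[C@H](OC(=O)C(=C)CBr)/C=C(/C)[C@@H](OC(=O)CC(C)C)C[C@H]1O[C@]1(C)CCOCc1ccc(OC)cc1 | intermediate
22 | (5R)-3-(bromomethyl)-5-[(1Z,3S)-2-methyl-3-(3-methylbutanoyloxy)-4-{(2R,3R)-3-[2-(4-methoxybenzyloxy)ethyl]-3-methyloxiran-2-yl}but-1-en-1-yl]furan-2(5H)-one | O=C1O[C@@H](C=C1CBr)/C=C(/C)[C@@H](OC(=O)CC(C)C)C[C@H]2O[C@]2(C)CCOCc2ccc(OC)cc2 | intermediate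
23 | (5R)-3-(bromomethyl)-5-[(1Z,3S)-4-{(2R,3R)-3-(2-hydroxyethyl)-3-methyloxiran-2-yl}-2-methyl-3-(3-methylbutanoyloxy)but-1-en-1-yl]furan-2(5H)-one | O=C1O[C@@H](C=C1CBr)/C=C(/C)[C@@H](OC(=O)CC(C)C)C[C@H]2O[C@]2(C)CCO | intermediate
24 | (5R)-3-(bromomethyl)-5-[(1Z,3S)-2-methyl-3-(3-methylbutanoyloxy)-4-{(2R,3R)-3-methyl-3-(2-oxoethyl)oxiran-2-yl}but-1-en-1-yl]furan-2(5H)-one | O=C1O[C@@H](C=C1CBr)/C=C(/C)[C@@H](OC(=O)CC(C)C)C[C@H]2O[C@]2(C)CC=O | intermediate
25 | allylchromium(III) dichloride of 24 (Cr on C13) | O=C1O[C@@H](C=C1C[Cr](Cl)Cl)/C=C(/C)[C@@H](OC(=O)CC(C)C)C[C@H]2O[C@]2(C)CC=O | intermediate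
26 | (1R,3S,4Z,6R,7R,8S,10R)-1,10-epoxy-8-hydroxy-3-(3-methylbutanoyloxy)germacra-4,11(13)-dien-12,6-olide | C=C1C(=O)O[C@@H]2/C=C(/C)[C@@H](OC(=O)CC(C)C)C[C@H]3O[C@]3(C)C[C@H](O)[C@@H]12 | intermediate
27 | (1R,3S,4Z,6R,7R,8R,10R)-8-[(2S,3S)-2,3-dimethyloxirane-2-carbonyloxy]-1,10-epoxy-3-(3-methylbutanoyloxy)germacra-4,11(13)-dien-12,6-olide | C=C1C(=O)O[C@@H]2/C=C(/C)[C@@H](OC(=O)CC(C)C)C[C@H]3O[C@]3(C)C[C@@H](OC(=O)[C@@]3(C)O[C@H]3C)[C@@H]12 | target

**Step count**
Total steps: 22. Longest linear sequence: 16 steps (steps 1–4 and 11–22).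

**Steps most likely to fail**

Step 21. Three processes threaten it. Lewis-acidic Cr(III) salts and the long reaction time at high dilution may open or eliminate the β,γ-epoxy aldehyde before it is trapped. Intermolecular allylation may compete with ring closure. Closure syn to C5 (cis-fused lactone) or with C9 pseudo-axial may compete; the latter would give the 8R alcohol directly, which would then be acylated with retention as in the fallback to step 22. The fallback replaces the in-situ organochromium by an isolable allylboron nucleophile that closes the ring thermally without metal salts, and sets out from 22. Palladium-catalysed borylation of the allylic bromide (B2pin2, Pd2(dba)3, DMSO) should give the allylboronate PMB ether F1. DDQ then gives the allylboronate alcohol F2, and Dess–Martin oxidation in dilute toluene gives the allylboronate aldehyde F3. On warming (2 mM, 50 °C) F3 should undergo intramolecular allylboration through the same chair transition state to the pinacol borate F4, which is hydrolysed on work-up to 26, where the route is rejoined.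

Step 22. SN2 displacement at the hindered C8 oxyphosphonium by the α,α-disubstituted carboxylate may be slow, so that elimination towards C9 or C7, or acylation with retention, takes over. The fallback inverts with a small nucleophile and then acylates with retention, and sets out from 26. A Mitsunobu reaction with formic acid should give the inverted 8R formate F5. Brief methanolysis (KHCO3, MeOH, 0 °C) should cleave only the formate and give the 8R alcohol F6. Yamaguchi esterification (14, 2,4,6-trichlorobenzoyl chloride, Et3N, then DMAP, toluene) then gives 27.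

Step 18. Metathesis of the electron-poor, 1,1-disubstituted bromomethyl acrylate may turn over slowly, with catalyst decomposition by the allylic bromide and thermal ionisation of the bis-allylic ester. The fallback closes the ring on a silyl-protected hydroxymethyl acrylate and introduces the bromide afterwards, and sets out from 20. Commercial ethyl 2-(hydroxymethyl)acrylate is silylated (TBSCl, imidazole) to ethyl 2-(silyloxymethyl)acrylate F7 and saponified (LiOH, THF–H2O) to 2-(silyloxymethyl)acrylic acid F8. Esterification of 20 with F8 (DIC, DMAP) gives the silyloxymethyl acrylate F9. Ring-closing metathesis (Grubbs II, CH2Cl2, 40 °C) gives the silyloxymethyl butenolide F10, and TBAF–AcOH gives the hydroxymethyl butenolide F11. Appel bromination (CBr4, PPh3, 0 °C) returns to 22.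

**Further compounds**
F1 | step 21 | allylboronate PMB ether (CH2Bpin in place of CH2Br in 22) | O=C1O[C@@H](C=C1CB2OC(C)(C)C(C)(C)O2)/C=C(/C)[C@@H](OC(=O)CC(C)C)C[C@H]3O[C@]3(C)CCOCc3ccc(OC)cc3
F2 | step 21 | allylboronate alcohol | O=C1O[C@@H](C=C1CB2OC(C)(C)C(C)(C)O2)/C=C(/C)[C@@H](OC(=O)CC(C)C)C[C@H]3O[C@]3(C)CCO
F3 | step 21 | allylboronate aldehyde | O=C1O[C@@H](C=C1CB2OC(C)(C)C(C)(C)O2)/C=C(/C)[C@@H](OC(=O)CC(C)C)C[C@H]3O[C@]3(C)CC=O
F4 | step 21 | pinacol borate of 26 (8-O-Bpin) | C=C1C(=O)O[C@@H]2/C=C(/C)[C@@H](OC(=O)CC(C)C)C[C@H]3O[C@]3(C)C[C@H](OB4OC(C)(C)C(C)(C)O4)[C@@H]12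
F5 | step 22 | 8R formate of the macrocycle | C=C1C(=O)O[C@@H]2/C=C(/C)[C@@H](OC(=O)CC(C)C)C[C@H]3O[C@]3(C)C[C@@H](OC=O)[C@@H]12
F6 | step 22 | 8R alcohol of the macrocycle | C=C1C(=O)O[C@@H]2/C=C(/C)[C@@H](OC(=O)CC(C)C)C[C@H]3O[C@]3(C)C[C@@H](O)[C@@H]12
F7 | step 18 | ethyl 2-[(tert-butyldimethylsilyloxy)methyl]acrylate | CCOC(=O)C(=C)CO[Si](C)(C)C(C)(C)C
F8 | step 18 | 2-[(tert-butyldimethylsilyloxy)methyl]acrylic acid | OC(=O)C(=C)CO[Si](C)(C)C(C)(C)C
F9 | step 18 | 2-(silyloxymethyl)acrylate of 20 | C=C[C@H](OC(=O)C(=C)CO[Si](C)(C)C(C)(C)C)/C=C(/C)[C@@H](OC(=O)CC(C)C)C[C@H]1O[C@]1(C)CCOCc1ccc(OC)cc1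
F10 | step 18 | 3-(silyloxymethyl)butenolide | O=C1O[C@@H](C=C1CO[Si](C)(C)C(C)(C)C)/C=C(/C)[C@@H](OC(=O)CC(C)C)C[C@H]2O[C@]2(C)CCOCc2ccc(OC)cc2
F11 | step 18 | 3-(hydroxymethyl)butenolide | O=C1O[C@@H](C=C1CO)/C=C(/C)[C@@H](OC(=O)CC(C)C)C[C@H]2O[C@]2(C)CCOCc2ccc(OC)cc2
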